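**Assumptions (stated once):**
- Fertidin is the p-anisate of jaeschkeanadiol, with the relative and absolute configuration in the given SMILES: trans-fused hydroazulene, 8a-Me β, 3-OH β, 3-iPr α, 3a-H α, 4-OAr α.
- The Rh [5+2] step is assumed to be stereoretentive at the quaternary cyclopropane carbon.
- The tartrate-derived ligand enantiomer in Step 3 is chosen to give the (1R) cyclopropane, and the ee is to be confirmed.

## Retrosynthetic overview
1. Fertidin ← jaeschkeanadiol (selective anisoylation of the secondary OH) ← iPr addition to the C3 ketone from the α-face.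
2. Hydroxy-ketone (4α-OH, 3a-Hα, trans-fused) ← SmI2 opening of an α,β-epoxy ketone ← nucleophilic epoxidation of the C3a=C4 enone of a hydroazulenone.
3. Hydroazulenone (bicyclo[5.3.0] dienone with angular Me) ← Rh(I)-catalysed intramolecular [5+2] of an ynone-tethered vinylcyclopropane. This forms the 7-ring and the 5-ring in one step and hands the cyclopropane quaternary stereocentre to C8a.
4. The cyclopropane is the first ring made: Charette asymmetric Simmons–Smith of an (E)-dienol from methacrolein, then chain extension by HWE, Cu–H reduction and Weinreb alkynylation.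

## Route

**Step 1**
Reactants: 1 methacrolein; 2 triethyl 2-phosphonopropionate
Product: 3 ethyl (2E)-2,4-dimethylpenta-2,4-dienoate
Conditions: NaH, THF, 0 °C → rt
Reagents that add atoms: 2, CCOC(=O)C(C)P(=O)(OCC)OCC (supplies =C(CH3)CO2Et)
Why: Horner–Wadsworth–Emmons olefination gives the trisubstituted E-enoate, with the ester trans to the isopropenyl group.

**Step 2**
Reactants: 3
Product: 4 (2E)-2,4-dimethylpenta-2,4-dien-1-ol
Conditions: DIBAL-H (2.5 equiv), CH2Cl2, −78 → 0 °C
Reagents that add atoms: none
Why: Ester-to-allylic alcohol reduction; both C=C bonds are untouched and E geometry is retained.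

**Step 3**
Reactants: 4; 5 diiodomethane
Product: 6 [(1R,2S)-1-methyl-2-(prop-1-en-2-yl)cyclopropyl]methanol
Conditions: Et2Zn, CH2I2, (4S,5S)-tartramide-derived butyl-dioxaborolane ligand, CH2Cl2, −10 °C → rt
Reagents that add atoms: 5, ICI (supplies the ring CH2)
Why: Charette enantioselective Simmons–Smith cyclopropanation is directed by the allylic alkoxide, so the dienol's allylic alkene reacts selectively and the ligand sets the quaternary carbinol-bearing carbon as (R). The E-alkene makes the isopropenyl trans to CH2OH, which also prevents the retro-Claisen-type rearrangement of a cis-formyl/vinylcyclopropane in Step 4.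

**Step 4**
Reactants: 6
Product: 7 (1R,2S)-1-methyl-2-(prop-1-en-2-yl)cyclopropane-1-carbaldehyde
Conditions: Dess–Martin periodinane, NaHCO3, CH2Cl2, rt
Reagents that add atoms: none
Why: Buffered DMP oxidation avoids acid-induced opening of the vinylcyclopropane, and the aldehyde cannot epimerise because its α-carbon is quaternary.

**Step 5**
Reactants: 7; 8 N-methoxy-N-methyl-2-(diethoxyphosphoryl)acetamide
Product: 9 (2E)-N-methoxy-N-methyl-3-[(1S,2S)-1-methyl-2-(prop-1-en-2-yl)cyclopropyl]prop-2-enamide
Conditions: NaH, THF, 0 °C → rt
Reagents that add atoms: 8, CCOP(=O)(OCC)CC(=O)N(C)OC (supplies =CH–C(=O)N(OMe)Me)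
Why: HWE olefination gives the E-unsaturated Weinreb amide. The descriptor at the quaternary carbon changes to S only because CIP priorities change; the spatial arrangement is unchanged.

**Step 6**
Reactants: 9
Product: 10 N-methoxy-N-methyl-3-[(1R,2S)-1-methyl-2-(prop-1-en-2-yl)cyclopropyl]propanamide
Conditions: [(Ph3P)CuH]6 (2 mol %), PhSiH3, toluene, rt
Reagents that add atoms: none
Why: Cu–H conjugate reduction is ionic, so it does not open the cyclopropane the way dissolving-metal reduction could, and it leaves the isopropenyl group and the Weinreb amide intact.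

**Step 7**
Reactants: 10; 11 ethynylmagnesium bromide
Product: 12 5-[(1R,2S)-1-methyl-2-(prop-1-en-2-yl)cyclopropyl]pent-1-yn-3-one
Conditions: HC≡CMgBr (3 equiv), THF, 0 °C; cold aq. NH4Cl quench
Reagents that add atoms: 11, C#C[Mg]Br (supplies C≡CH)
Why: Weinreb ketone synthesis stops at the ynone because of the stable chelated intermediate; the three-atom tether needed for the 5-ring is now in place.

**Step 8**
Reactants: 12
Product: 13 (8aR)-6,8a-dimethyl-1,5,8,8a-tetrahydroazulen-3(2H)-one (cross-conjugated dienone; C3a=C4 conjugated to the C3 ketone, plus C6=C7)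
Conditions: [Rh(CO)2Cl]2 (5 mol %), DCE (0.02 M), Ar, 80 °C
Reagents that add atoms: none (isomerisation)
Why: Wender-type Rh(I) intramolecular [5+2] of a vinylcyclopropane and an alkyne. The three-atom tether forces cleavage of the proximal C1'–C2' cyclopropane bond, so the 5-ring (C8a–C1–C2–C3–C3a) and the 7-ring (C3a–C4–C5–C6=C7–C8–C8a) form together. The isopropenyl methyl becomes the C6 methyl, and the quaternary stereocentre is retained as (8aR). This is an extension of known chemistry to a quaternary tether-bearing cyclopropane carbon and an ynone acceptor.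

**Step 9**
Reactants: 13; 14 hydrogen peroxide
Product: 15 α,β-epoxy ketone (3a,4-epoxide, O on the face opposite the 8a-CH3; 8aR), SMILES in the list
Conditions: 30% H2O2, NaOH (aq.), MeOH, 0 °C
Reagents that add atoms: 14, OO (supplies the epoxide O)
Why: Weitz–Scheffer nucleophilic epoxidation reacts only at the electron-poor enone and not at the isolated trisubstituted C6=C7 alkene. Attack is expected anti to the angular methyl, which fixes the C4 oxygen as α.

**Step 10**
Reactants: 15
Product: 16 (3aS,4S,8aR)-4-hydroxy-6,8a-dimethyl-1,3a,4,5,8,8a-hexahydroazulen-3(2H)-one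
Conditions: SmI2 (2.5 equiv), THF/MeOH, −78 °C
Reagents that add atoms: none (H from MeOH)
Why: SmI2 reductively cleaves the C3a–O bond α to the ketone (Molander α,β-epoxy ketone to β-hydroxy ketone), keeping the C4–O configuration. The Sm(III) enolate is protonated at C3a from the face anti to the angular Me, which sets the trans ring fusion (3a-Hα) and leaves the 4α-OH.

**Step 11**
Reactants: 16; 17 isopropylmagnesium chloride
Product: 18 jaeschkeanadiol, (3R,3aS,4S,8aR)-6,8a-dimethyl-3-(propan-2-yl)-1,2,3,3a,4,5,8,8a-octahydroazulene-3,4-diol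
Conditions: anhydrous CeCl3, iPrMgCl·LiCl (3 equiv), THF, −78 → −20 °C
Reagents that add atoms: 17, CC(C)[Mg]Cl (supplies iPr)
Why: CeCl3-mediated Grignard addition to the cyclopentanone occurs from the α-face, anti to the angular methyl and helped by the chelated 4-alkoxide. This puts iPr α and OH β, and CeCl3 suppresses enolisation that would epimerise C3a or cause retro-aldol.

**Step 12**
Reactants: 18; 19 4-methoxybenzoyl (p-anisoyl) chloride
Product: 20 fertidin
Conditions: 4-MeOC6H4COCl, DMAP, Et3N, CH2Cl2, 0 °C → rt
Reagents that add atoms: 19, COc1ccc(cc1)C(Cl)=O (supplies 4-MeOC6H4C(=O)–)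
Why: Nucleophilic acyl substitution is chemoselective for the secondary C4–OH, and the hindered tertiary C3–OH stays free. If Step 9 had given the β-epoxide, this step would instead be a Mitsunobu reaction with p-anisic acid, which inverts C4 while esterifying.

## Compound list
1 | methacrolein | C=C(C)C=O | starting material
2 | triethyl 2-phosphonopropionate | CCOC(=O)C(C)P(=O)(OCC)OCC | starting material
3 | ethyl (2E)-2,4-dimethylpenta-2,4-dienoate | CCOC(=O)/C(C)=C/C(C)=C | intermediate
4 | (2E)-2,4-dimethylpenta-2,4-dien-1-ol | OC/C(C)=C/C(C)=C | intermediate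
5 | diiodomethane | ICI | starting material
6 | [(1R,2S)-1-methyl-2-(prop-1-en-2-yl)cyclopropyl]methanol | OC[C@]1(C)C[C@H]1C(C)=C | intermediate
7 | (1R,2S)-1-methyl-2-(prop-1-en-2-yl)cyclopropane-1-carbaldehyde | O=C[C@]1(C)C[C@H]1C(C)=C | intermediate
8 | N-methoxy-N-methyl-2-(diethoxyphosphoryl)acetamide | CCOP(=O)(OCC)CC(=O)N(C)OC | starting material
9 | (2E)-N-methoxy-N-methyl-3-[(1S,2S)-1-methyl-2-(prop-1-en-2-yl)cyclopropyl]prop-2-enamide | CON(C)C(=O)/C=C/[C@]1(C)C[C@H]1C(C)=C | intermediate
10 | N-methoxy-N-methyl-3-[(1R,2S)-1-methyl-2-(prop-1-en-2-yl)cyclopropyl]propanamide | CON(C)C(=O)CC[C@]1(C)C[C@H]1C(C)=C | intermediate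
11 | ethynylmagnesium bromide | C#C[Mg]Br | starting material
12 | 5-[(1R,2S)-1-methyl-2-(prop-1-en-2-yl)cyclopropyl]pent-1-yn-3-one | C#CC(=O)CC[C@]1(C)C[C@H]1C(C)=C | intermediate
13 | (8aR)-6,8a-dimethyl-1,5,8,8a-tetrahydroazulen-3(2H)-one | O=C1CC[C@]2(C)CC=C(C)CC=C12 | intermediate
14 | hydrogen peroxide | OO | starting material
15 | 3a,4-epoxy ketone of 13, O anti to the 8a-CH3 | O=C1CC[C@]2(C)CC=C(C)C[C@@H]3O[C@@]132 | intermediate
16 | (3aS,4S,8aR)-4-hydroxy-6,8a-dimethyl-1,3a,4,5,8,8a-hexahydroazulen-3(2H)-one | O=C1CC[C@]2(C)CC=C(C)C[C@H](O)[C@@H]12 | intermediate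
17 | isopropylmagnesium chloride | CC(C)[Mg]Cl | starting material
18 | jaeschkeanadiol, (3R,3aS,4S,8aR)-6,8a-dimethyl-3-isopropyl-octahydroazulene-3,4-diol | O[C@H]2CC(C)=CC[C@@]3(C)CC[C@@](O)(C(C)C)[C@H]23 | intermediate
19 | 4-methoxybenzoyl chloride | COc1ccc(cc1)C(Cl)=O | starting material
20 | fertidin, (3R,3aS,4S,8aR)-3-hydroxy-6,8a-dimethyl-3-isopropyl-octahydroazulen-4-yl 4-methoxybenzoate | COc1ccc(C(=O)O[C@H]2CC(C)=CC[C@@]3(C)CC[C@@](O)(C(C)C)[C@H]23)cc1 | target

## Totals
Total steps: 12. Longest linear sequence: 12 (methacrolein → fertidin).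

## Three steps most likely to fail
1. **Step 8 (Rh [5+2]).** A quaternary tether-bearing cyclopropane carbon with an ynone acceptor may be sluggish, may cleave the wrong cyclopropane bond, or may not retain configuration at C8a.
   Fallback (changes the approach): build the cyclopentane first. Make the angular quaternary centre by Pd-catalysed asymmetric allylic alkylation of a 2-methylcyclopentanone-derived allyl β-ketoester, then close the 7-ring by RCM and carry on to 16/18.
2. **Step 10 (SmI2 opening and C3a protonation).** The Sm enolate could be protonated from the wrong face, or epimerise to cis-fused ketone if that is the thermodynamic isomer.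
   Fallback (changes the approach): add iPr to enone 13 first, giving a tertiary allylic alcohol. Then do a VO(acac)2/TBuOOH epoxidation syn to that OH and a Cp2TiCl-mediated radical epoxide opening with 1,4-cyclohexadiene, so that C3a–H is set by irreversible H-atom transfer anti to the methyl. Finish with Mitsunobu esterification using p-anisic acid, which inverts C4.
3. **Step 3 (Charette cyclopropanation).** Over-cyclopropanation of the isopropenyl group, or the wrong enantioface for this trisubstituted dienol, would give the wrong or low-ee quaternary centre.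
   Fallback (changes the approach): run racemic Furukawa cyclopropanation of 4 with Et2Zn/CH2I2 and resolve cyclopropylmethanol 6 by lipase-catalysed acetylation (vinyl acetate).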